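The constants were set for the occasion; the run is a simulation.

We begin with an easy count: each impurity takes one enzyme out of the round for good, while turning substrate over costs enzyme nothing.

substrate 20 mM; enzyme 10 µM; impurity 4.3 µM

    substrate + enzyme → product + enzyme, rate k1*[substrate]^2.5*[enzyme]/(1 + ([substrate]/Kh1)^2.5) (Kh1 = 12.9 mM, k1 = 9.15 × 10⁷ L²·⁵ mol⁻²·⁵ s⁻¹)
    enzyme + impurity → spent catalyst (k2 = 7.15 × 10⁵ L mol⁻¹ s⁻¹)

- the form that holds most of the catalyst when 5.0% of the substrate are converted (spent catalyst / enzyme)
- its share of the catalyst then
- factor on the rate of making product when 5.0% of the substrate are converted if enzyme is charged twice over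
- factor on the rate when 5.0% of the substrate are converted if enzyme is charged at 50 µM instead

Turn the question round and ask what spent catalyst would need in order to hold most of the catalyst. Its amount cannot pass the impurity charge, and impurity is the limiting reagent of the second step, with 4.3 µM charged, less than the 10 µM of enzyme. So the impurity charge would have to exceed half of the enzyme charge, but in this flask it is less than that, at 43.0% of the enzyme charge, and enzyme cannot fall below 5.70 µM.

The share needs the balance of impurity. Substrate and impurity both fall in proportion to c(enzyme), so how far impurity has fallen follows from how much substrate is converted, and neither time nor c(enzyme) enters. Each enzyme turns over 1300 s⁻¹ at the start and 1250 s⁻¹ at the mark. With the mean of these, converting 1.00 mM gives c(impurity) a logarithmic fall of 0.561, and 1.85 µM of impurity goes. We call this the toll, the enzyme lost by a given conversion, whatever the enzyme charge, with the substrate and impurity charges held. So enzyme keeps 81.5%. At equal conversion the rate follows free enzyme, which gives factors of 2.23 for the doubled charge and 5.91 for 50 µM.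

The forecast names enzyme at 81.5%, with factors 2.23 and 5.91, on the ground that “the impurity consumed depends only on substrate converted, whatever the enzyme charge”. That is our road too, and our numbers.

The simulation gives enzyme at 81.5%, with factors 2.23 and 5.91. The mark comes after 0.0875 s, against a half-life of impurity of 0.0969 s at the enzyme charge, and spent catalyst then stands at 18.5%, the toll of 1.85 µM on 10 µM. In the flask charged with 50 µM, the same toll would be 3.70% of the catalyst, and that run reads 3.69% spent catalyst.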